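The green run had used 50.8% of the two substrates together at its last reading, 60.0 s, and midnight runs 3.0 min, so the question is where midnight stops; here is the quick number you wanted.

| setting | green | blue | midnight | dusk |
|---|---|---|---|---|
| left-handed substrate | 5 mM | 2.5 mM | 5.0 mM | 5.0 mM |
| right-handed substrate | 5 mM | 2.5 mM | 5.0 mM | 5.0 mM |
| solid reagent | 1.2 equiv | 1.2 equiv | 1.20 equiv | 1.20 equiv |
| free catalyst | 1 mol% | 1 mol% | 1 mol% | 0.25 mol% |
| impurity | 15 µM | 10 µM | 10 µM | 10 µM |
| remark | run made earlier | run made earlier |  |  |
| time |  |  | 3.0 min | 3.0 min |

- green (time / s: right-handed substrate / %, left-handed substrate / %, left-handed product / %): 10.0: 47.1, 48.4, 1.9; 20.0: 41.0, 45.3, 5.1; 30.0: 35.2, 41.1, 9.0; 40.0: 29.6, 38.2, 12.9; 50.0: 24.8, 34.2, 16.6; 60.0: 19.6, 29.6, 20.7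
- blue (time / s: right-handed substrate / %, left-handed substrate / %, left-handed product / %): 10.0: 47.1, 48.3, 1.8; 20.0: 41.1, 44.4, 5.2; 30.0: 34.2, 40.9, 9.5; 40.0: 27.1, 36.0, 14.8; 50.0: 22.1, 31.6, 19.2; 60.0: 18.9, 29.8, 20.9

(standard deviation of a reading: 0.5 percentage points)

- free catalyst is single-handed; left-handed substrate and right-handed substrate are mirror images of each other, charged as a racemate, each of them at the stated concentration
- solid reagent is a solid; its amount is given per volume of the solution
- the numbers in the tables scatter with a standard deviation of 0.5 percentage points
- at the start none of the solid reagent is in solution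
- an excess is the difference of the two amounts in percent of their sum
- an excess is below zero if the other one leads

* the winner by excess of right-handed substrate over left-handed substrate among what is left of the two; "neither" if no more than 2 percentage points parts them (midnight / dusk / neither)
* excess of right-handed substrate over left-handed substrate among what is left of the two at the end, midnight
* excess of right-handed substrate over left-handed substrate among what is left of the two at the end, dusk

If each product takes one solid reagent, then 1.20 equiv counted on the left-handed substrate makes the solid reagent the limiting reagent. The ceiling C, the part of both substrates together that the charged solid reagent can convert, is 60.0%. Green's figure is below it. If each impurity removes one catalyst, midnight keeps 40.0 µM, more than green's 35.0 µM, and it runs 3.0 min, so we put midnight at C.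

Let l and r be the fractions left of the left-handed and right-handed substrate. If the two rates go with l and r at a constant ratio s, the selectivity factor, integration gives r = l^s. The last readings of green and blue together give s = 1.83, and green at 30.0 s reads 1.79. Setting the mean of l and r to what C leaves gives l = 51.0% and r = 29.1%, an excess of −27.4%.

Dusk keeps 2.50 µM of catalyst. Green's pace scaled to that gives 11.9% conversion, below C, and the same law at small conversion gives −3.98%.

The forecast has −95% for midnight and −12% for dusk, winner dusk, and says “Reagent suffices”. We differ on both numbers and agree on the winner.

    free catalyst + left-handed substrate ⇌ catalyst intermediate A (K = 380 M⁻¹, k = 33800 M⁻¹ s⁻¹)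
    solid reagent ⇌ coupling partner, rate k2*(cs2 - [coupling partner]) while solid is left; crystals form when [coupling partner] > cs2 (solubility = 2.00 mM, k = 0.0720 s⁻¹)
    free catalyst + impurity → spent catalyst (k = 4.29 × 10⁶ M⁻¹ s⁻¹)
    coupling partner + catalyst intermediate A → free catalyst + left-handed product (k = 7950 M⁻¹ s⁻¹)
    coupling partner + catalyst intermediate B → free catalyst + right-handed product (k = 3240 M⁻¹ s⁻¹)
    left-handed product ⇌ right-handed product (k = 0.00280 s⁻¹)
    free catalyst + right-handed substrate ⇌ catalyst intermediate B (K = 1670 M⁻¹, k = 1.55 × 10⁵ M⁻¹ s⁻¹)

Midnight gives −27.9% and dusk −10.4%, so the winner is dusk. At the end of midnight 60.3% of the two substrates has reacted, level with C, with the solid reagent at 0% and the coupling partner at 2.70 × 10⁻⁸ mM. A neighbour flask is midnight with 4.80 equiv of solid reagent, which lifts the ceiling to 240%, above the whole charge. In that neighbour flask the left-handed substrate stands at 0%, the right-handed substrate at 0%, and the excess is −100.0%.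

Readings and results stem from a simulated flask for substances that don't exist; scatter was added.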